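**Plan**

1. Numbering (germacrane): ring A is the ten-membered carbocycle C1–C10 (C1 ketone, C3 OH, C4=C5, C8 O-angelate, C9 OAc, C10 OH/CH3); ring B is the lactone O–C6–C7–C11(=C13)–C12.
2. Retrosynthesis: remove the two esters and C13; read the α-ketol C1(=O)–C10(OH)CH3 as an oxidised pinacol and cut ring A at C1–C10 to a C1 aldehyde / C10 methyl ketone; then cut C8–C9 (hydroxyacetone aldol) and C6–C7 (succinate aldol).
3. Forward: (Z)-enal C1–C6 (steps 1–7); succinate aldol/lactonisation makes ring B; proline aldol adds C9, C10 and the C10 methyl; SmI2 pinacol closes ring A; then C13 methylenation, C1 oxidation, acylations, desilylation.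
4. Stereochemistry: C3 from Alpine-Borane reduction, 4Z from syn-carbocupration, C6/C7 from the oxazolidinone auxiliary, C8/C9 from L-proline, C10 from Felkin–Anh addition of the C1 ketyl anti to the C9–O bond.
5. Enabling feature: the vicinal C1/C10 oxygen pair (pinacol retron) and three rigid elements between them — the (Z)-C4=C5 alkene, the trans-fused ring B and a cis-dioxolane on C8/C9 — which fold the chain so that C1 and C10 can meet.

Key step: step 16

Remark: the C1 carbinol in 23 and 26 and C11 in the transient 24 and 25 are temporary stereocentres that are destroyed later; their configuration does not matter and they are written without descriptor.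

**Route**

Step 1
Reactants: 1 3-[(tert-butyldimethylsilyl)oxy]propanal; 2 methyl propiolate
Product: 3 racemic methyl 6-[(tert-butyldimethylsilyl)oxy]-4-hydroxyhex-2-ynoate
Conditions: 2, LDA (LiN(i-Pr)2), THF, −78 °C; then 1; AcOH, −78 °C
Reagents that add atoms: none
Why: Lithium methyl propiolate, formed and kept at −78 °C, should add 1,2 to the unhindered aldehyde (acetylide addition), the racemic carbinol being corrected by the oxidation–reduction of steps 2 and 3.

Step 2
Reactants: 3 racemic propargylic alcohol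
Product: 4 methyl 6-[(tert-butyldimethylsilyl)oxy]-4-oxohex-2-ynoate
Conditions: Dess–Martin periodinane, pyridine, CH2Cl2, 0 °C → rt
Reagents that add atoms: none
Why: Dess–Martin oxidation converts the propargylic alcohol into the ynone under nearly neutral conditions that should spare the β-silyloxy group and the ynoate.

Step 3
Reactants: 4 ynone
Product: 5 methyl (4R)-6-[(tert-butyldimethylsilyl)oxy]-4-hydroxyhex-2-ynoate
Conditions: (R)-Alpine-Borane (B-isopinocampheyl-9-BBN from (+)-α-pinene), THF, rt; then HOCH2CH2NH2, Et2O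
Reagents that add atoms: none
Why: Midland reduction, in which hydride passes from the pinanyl group through a boat-like six-membered transition state with the slim alkynyl group in the hindered position, gives the (R)-carbinol from 1-alkyn-3-ones and 4-oxo-2-alkynoates with the reagent from (+)-α-pinene, so C3 should be set as (R).

Step 4
Reactants: 5 (R)-propargylic alcohol
Product: 6 methyl (4R)-6-[(tert-butyldimethylsilyl)oxy]-4-[(tert-butyldiphenylsilyl)oxy]hex-2-ynoate
Conditions: TBDPSCl, imidazole, DMF, rt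
Reagents that add atoms: tert-butyl(chloro)diphenylsilane, CC(C)(C)[Si](Cl)(c1ccccc1)c1ccccc1
Why: Standard silylation; the acid-stable TBDPS ether is chosen so that it outlives removal of the primary TBS ether (step 14) and the acetonide hydrolysis (step 19).

Step 5
Reactants: 6 silylated ynoate
Product: 7 methyl (2Z,4R)-6-[(tert-butyldimethylsilyl)oxy]-4-[(tert-butyldiphenylsilyl)oxy]-3-methylhex-2-enoate
Conditions: Me2CuLi (from CuI and 2 MeLi), THF, −78 °C; MeOH, −78 °C
Reagents that add atoms: lithium dimethylcuprate, [Li+].C[Cu-]C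
Why: syn-Carbocupration of the ynoate and protonation of the alkenylcopper at −78 °C, before it can equilibrate through the allenoate, place CH3 and H cis, so the ester and the C3 chain should end up cis, which is the (4Z) geometry of the target.

Step 6
Reactants: 7 (Z)-enoate
Product: 8 (2Z,4R)-6-[(tert-butyldimethylsilyl)oxy]-4-[(tert-butyldiphenylsilyl)oxy]-3-methylhex-2-en-1-ol
Conditions: i-Bu2AlH (DIBAL-H), CH2Cl2, −78 °C; aq. potassium sodium tartrate
Reagents that add atoms: none
Why: DIBAL-H reduces the enoate 1,2 to the allylic alcohol without touching the alkene geometry or the silyl ethers.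

Step 7
Reactants: 8 (Z)-allylic alcohol
Product: 9 (2Z,4R)-6-[(tert-butyldimethylsilyl)oxy]-4-[(tert-butyldiphenylsilyl)oxy]-3-methylhex-2-enal
Conditions: Dess–Martin periodinane, pyridine, CH2Cl2, 0 °C
Reagents that add atoms: none
Why: Buffered Dess–Martin oxidation gives the (Z)-enal without acid or base that could isomerise it to the (E)-enal, and the aldehyde is used at once.

Step 8
Reactants: 10 (4S)-4-benzyl-1,3-oxazolidin-2-one; 11 methyl 4-chloro-4-oxobutanoate
Product: 12 methyl 4-[(4S)-4-benzyl-2-oxo-1,3-oxazolidin-3-yl]-4-oxobutanoate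
Conditions: n-BuLi, THF, −78 °C; then 11, −78 → 0 °C
Reagents that add atoms: none
Why: N-Acylation of the lithiated oxazolidinone by the acid chloride is fast and selective over the methyl ester.

Step 9
Reactants: 12 succinyl imide; 9 (Z)-enal
Product: 14 trans-γ-lactone N-acyl oxazolidinone, via syn-aldol adduct 13 (not isolated)
Conditions: 12, Bu2BOTf, i-Pr2NEt, CH2Cl2, −78 → 0 °C; 9, −78 → 0 °C; pH 7 buffer, MeOH, H2O2, 0 °C; then PPTS (cat.), CH2Cl2, rt
Reagents that add atoms: none
Why: Evans syn-aldol reaction, in which the (Z)-boron enolate (formed next to the imide, not the ester) reacts through a Zimmerman–Traxler chair on the face away from the benzyl group, should set C6 and C7 as drawn, and the γ-hydroxy ester then closes to the trans-disubstituted γ-lactone (ring B) with loss of methanol.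

Step 10
Reactants: 14 lactone imide
Product: 15 (2R,3S)-lactone carboxylic acid
Conditions: LiOH, H2O2, THF/H2O, 0 °C; Na2SO3; 1 M HCl to pH 3
Reagents that add atoms: hydrogen peroxide (as LiOOH), OO
Why: Hydroperoxide attacks the exocyclic imide carbonyl selectively (standard auxiliary cleavage), and any lactone opened by hydroxide should close again on acidification because only the five-membered lactone can form.

Step 11
Reactants: 15 lactone acid
Product: 17 (2R,3S)-lactone aldehyde, via acid chloride 16 (not isolated)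
Conditions: 1-chloro-N,N,2-trimethylprop-1-en-1-amine, CH2Cl2, 0 °C → rt; then LiAlH(O-t-Bu)3, THF, −78 °C
Reagents that add atoms: none
Why: Neutral acid chloride formation followed by reduction with the hindered hydride LiAlH(O-t-Bu)3 at −78 °C stops at the aldehyde and leaves the lactone alone, and without base C7 should not epimerise (the trans arrangement is in any case the stable one).

Step 12
Reactants: 17 lactone aldehyde; 18 hydroxyacetone
Product: 19 anti-dihydroxy ketone (C8 and C9 carbinols)
Conditions: L-proline (30 mol %), 18 (excess), DMSO, rt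
Reagents that add atoms: none
Why: In the proline-catalysed direct aldol reaction of hydroxyacetone the hydroxy-enamine of L-proline reacts at its oxygenated carbon with the Re face of the α-branched aldehyde in the acid-organised chair-like transition state, which gives anti-1,2-diols and should set C8 and C9 under catalyst control as (1S,2S) in the side chain.

Step 13
Reactants: 19 anti-diol
Product: 20 cis-acetonide methyl ketone
Conditions: Me2C(OMe)2, PPTS (cat.), CH2Cl2, rt
Reagents that add atoms: 2,2-dimethoxypropane, COC(C)(C)OC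
Why: The anti-diol closes to the cis-4,5-disubstituted dioxolane, which protects the α-hydroxy ketone for the reductive step and holds C7 and C10 on the same side of a five-membered ring.

Step 14
Reactants: 20 acetonide
Product: 21 primary alcohol (C1 hydroxyl free)
Conditions: HF·pyridine, pyridine, THF, 0 °C
Reagents that add atoms: none
Why: Buffered HF·pyridine removes the primary TBS ether far faster than the secondary TBDPS ether and does not touch the acetonide.

Step 15
Reactants: 21 primary alcohol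
Product: 22 keto-aldehyde (C1 aldehyde and C10 methyl ketone)
Conditions: Dess–Martin periodinane, pyridine, CH2Cl2, 0 °C
Reagents that add atoms: none
Why: Buffered Dess–Martin oxidation gives the β-silyloxy aldehyde without β-elimination or epimerisation at C9, and the keto-aldehyde is used immediately.

Step 16
Reactants: 22 keto-aldehyde
Product: 23 ten-membered 1,10-diol
Conditions: SmI2 (0.1 M in THF, 2.5 equiv, added over 3 h) to 22 (2 mM in THF), −78 °C → 0 °C; H2O
Reagents that add atoms: none
Why: SmI2 (divalent samarium) transfers one electron to the aldehyde, the more easily reduced carbonyl, to give a samarium-bound C1 ketyl radical that adds to the samarium-activated C10 acetyl carbon, and a second electron transfer and protonation give the diol. The closest known reaction types are the SmI2 and low-valent-titanium keto-aldehyde pinacol macrocyclisations to medium and large carbocycles and the SmI2 pinacol carbocyclisation of α-alkoxy dicarbonyl compounds. Ring A (C1–C10) closes by a 10-exo-trig radical addition to the C=O bond, helped by the (4Z)-alkene, the trans-fused ring B and the cis-dioxolane, which leave few free rotors between the two reacting carbons. C10 is set by attack anti to the C9–O bond (polar Felkin–Anh arrangement, reinforced by repulsion between the ketyl oxygen and the dioxolane oxygen), the usual sense of SmI2 pinacol couplings next to an alkoxy group, while the C1 carbinol configuration is irrelevant because C1 is oxidised in step 18. The step needs chemoselection for the aldehyde over the α-alkoxy ketone (otherwise the C9 oxygen is lost reductively) and cyclisation over dimerisation, which slow addition of SmI2 to a 2 mM solution at −78 °C without HMPA or proton donor should secure. No Michael acceptor is present at this stage (C13 is added afterwards), and the lactone, silyl ether and trisubstituted alkene are inert to SmI2.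

Step 17
Reactants: 23 1,10-diol
Product: 26 α-methylene lactone diol, via Mannich base 24 (not isolated), via ammonium iodide 25 (not isolated)
Conditions: LDA (LiN(i-Pr)2, 3.5 equiv), THF, −78 °C; H2C=NMe2+ I−, −78 °C → rt; H2O; then MeI, THF/MeOH, rt; then aq. NaHCO3, EtOAc, rt
Reagents that add atoms: N,N-dimethylmethyleneiminium iodide (Eschenmoser's salt), C=[N+](C)C.[I-]
Why: α-Methylenation of the lactone through its lithium enolate (the two alkoxides are spectators and no ketone is present at this stage) by Mannich reaction with Eschenmoser's salt, quaternisation and E1cB loss of trimethylamine gives the exocyclic C11=C13 alkene and destroys the C11 stereocentre of the intermediates.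

Step 18
Reactants: 26 α-methylene lactone diol
Product: 27 α-ketol (C1 ketone and C10 tertiary alcohol)
Conditions: Dess–Martin periodinane, pyridine, CH2Cl2, 0 °C → rt
Reagents that add atoms: none
Why: Only the secondary C1 carbinol can be oxidised (the C10 hydroxyl is tertiary), so Dess–Martin oxidation should give the α-ketol without cleaving the C1–C10 bond.

Step 19
Reactants: 27 acetonide α-ketol
Product: 28 8,9,10-triol
Conditions: AcOH/H2O (4:1), 40 °C
Reagents that add atoms: none
Why: Aqueous acetic acid hydrolyses the strained cis-dioxolane while the secondary TBDPS ether, the lactone and the α-ketol should survive.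

Step 20
Reactants: 28 triol; 29 angelic acid
Product: 31 8-O-angelate, via mixed anhydride 30 (not isolated)
Conditions: 29, 2,4,6-trichlorobenzoyl chloride, Et3N, toluene, rt; then 28, toluene, 80 °C
Reagents that add atoms: none
Why: Yamaguchi-type esterification through the mixed anhydride without DMAP (to avoid angelate-to-tiglate isomerisation) should put the bulky acyl group on the C8 hydroxyl, which has only a CH neighbour in ring B, rather than on the C9 hydroxyl next to the fully substituted C10, while the tertiary C10 hydroxyl is inert.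

Step 21
Reactants: 31 8-O-angelate
Product: 32 8-O-angelate 9-O-acetate (3-O-TBDPS ether of the target)
Conditions: Ac2O, pyridine, DMAP (cat.), CH2Cl2, 0 °C
Reagents that add atoms: acetic anhydride, CC(=O)OC(C)=O
Why: The small acetyl donor acylates the remaining secondary C9 hydroxyl, and the tertiary C10 hydroxyl should not react at 0 °C.

Step 22
Reactants: 32 silyl ether
Product: 33 target CNP0308559.3
Conditions: HF·pyridine, THF, 0 °C → rt
Reagents that add atoms: none
Why: Acidic fluoride removes the TBDPS ether without the basic conditions that would cause acyl migration, retro-aldol cleavage or β-elimination of the C3 hydroxyl.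

**Compound list**

1 | 3-[(tert-butyldimethylsilyl)oxy]propanal | O=CCCO[Si](C)(C)C(C)(C)C | starting material
2 | methyl propiolate (methyl prop-2-ynoate) | C#CC(=O)OC | starting material
3 | methyl 6-[(tert-butyldimethylsilyl)oxy]-4-hydroxyhex-2-ynoate, racemic | COC(=O)C#CC(O)CCO[Si](C)(C)C(C)(C)C | intermediate
4 | methyl 6-[(tert-butyldimethylsilyl)oxy]-4-oxohex-2-ynoate | COC(=O)C#CC(=O)CCO[Si](C)(C)C(C)(C)C | intermediate
5 | methyl (4R)-6-[(tert-butyldimethylsilyl)oxy]-4-hydroxyhex-2-ynoate | COC(=O)C#C[C@H](O)CCO[Si](C)(C)C(C)(C)C | intermediate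
6 | methyl (4R)-6-[(tert-butyldimethylsilyl)oxy]-4-[(tert-butyldiphenylsilyl)oxy]hex-2-ynoate | COC(=O)C#C[C@H](O[Si](c1ccccc1)(c1ccccc1)C(C)(C)C)CCO[Si](C)(C)C(C)(C)C | intermediate
7 | methyl (2Z,4R)-6-[(tert-butyldimethylsilyl)oxy]-4-[(tert-butyldiphenylsilyl)oxy]-3-methylhex-2-enoate | COC(=O)/C=C(/C)[C@H](O[Si](c1ccccc1)(c1ccccc1)C(C)(C)C)CCO[Si](C)(C)C(C)(C)C | intermediate
8 | (2Z,4R)-6-[(tert-butyldimethylsilyl)oxy]-4-[(tert-butyldiphenylsilyl)oxy]-3-methylhex-2-en-1-ol | OC/C=C(/C)[C@H](O[Si](c1ccccc1)(c1ccccc1)C(C)(C)C)CCO[Si](C)(C)C(C)(C)C | intermediate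
9 | (2Z,4R)-6-[(tert-butyldimethylsilyl)oxy]-4-[(tert-butyldiphenylsilyl)oxy]-3-methylhex-2-enal | O=C/C=C(/C)[C@H](O[Si](c1ccccc1)(c1ccccc1)C(C)(C)C)CCO[Si](C)(C)C(C)(C)C | intermediate
10 | (4S)-4-benzyl-1,3-oxazolidin-2-one | O=C1N[C@@H](Cc2ccccc2)CO1 | starting material
11 | methyl 4-chloro-4-oxobutanoate | COC(=O)CCC(Cl)=O | starting material
12 | methyl 4-[(4S)-4-benzyl-2-oxo-1,3-oxazolidin-3-yl]-4-oxobutanoate | COC(=O)CCC(=O)N1[C@@H](Cc2ccccc2)COC1=O | intermediate
13 | methyl (3S,4R,5Z,7R)-3-{[(4S)-4-benzyl-2-oxo-1,3-oxazolidin-3-yl]carbonyl}-9-[(tert-butyldimethylsilyl)oxy]-7-[(tert-butyldiphenylsilyl)oxy]-4-hydroxy-6-methylnon-5-enoate (syn-aldol adduct) | COC(=O)C[C@@H]([C@H](O)/C=C(/C)[C@H](O[Si](c3ccccc3)(c3ccccc3)C(C)(C)C)CCO[Si](C)(C)C(C)(C)C)C(=O)N1[C@@H](Cc2ccccc2)COC1=O | intermediate (not isolated)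
14 | (4S)-4-benzyl-3-({(2R,3S)-2-[(1Z,3R)-5-[(tert-butyldimethylsilyl)oxy]-3-[(tert-butyldiphenylsilyl)oxy]-2-methylpent-1-en-1-yl]-5-oxooxolan-3-yl}carbonyl)-1,3-oxazolidin-2-one (trans-lactone, ring B) | C1C(=O)O[C@H](/C=C(/C)[C@H](O[Si](c3ccccc3)(c3ccccc3)C(C)(C)C)CCO[Si](C)(C)C(C)(C)C)[C@H]1C(=O)N1[C@@H](Cc2ccccc2)COC1=O | intermediate
15 | (2R,3S)-2-[(1Z,3R)-5-[(tert-butyldimethylsilyl)oxy]-3-[(tert-butyldiphenylsilyl)oxy]-2-methylpent-1-en-1-yl]-5-oxooxolane-3-carboxylic acid | C1C(=O)O[C@H](/C=C(/C)[C@H](O[Si](c3ccccc3)(c3ccccc3)C(C)(C)C)CCO[Si](C)(C)C(C)(C)C)[C@H]1C(=O)O | intermediate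
16 | (2R,3S)-2-[(1Z,3R)-5-[(tert-butyldimethylsilyl)oxy]-3-[(tert-butyldiphenylsilyl)oxy]-2-methylpent-1-en-1-yl]-5-oxooxolane-3-carbonyl chloride | C1C(=O)O[C@H](/C=C(/C)[C@H](O[Si](c3ccccc3)(c3ccccc3)C(C)(C)C)CCO[Si](C)(C)C(C)(C)C)[C@H]1C(Cl)=O | intermediate (not isolated)
17 | (2R,3S)-2-[(1Z,3R)-5-[(tert-butyldimethylsilyl)oxy]-3-[(tert-butyldiphenylsilyl)oxy]-2-methylpent-1-en-1-yl]-5-oxooxolane-3-carbaldehyde | C1C(=O)O[C@H](/C=C(/C)[C@H](O[Si](c3ccccc3)(c3ccccc3)C(C)(C)C)CCO[Si](C)(C)C(C)(C)C)[C@H]1C=O | intermediate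
18 | hydroxyacetone (1-hydroxypropan-2-one) | CC(=O)CO | starting material
19 | (4R,5R)-4-[(1S,2S)-1,2-dihydroxy-3-oxobutyl]-5-[(1Z,3R)-5-[(tert-butyldimethylsilyl)oxy]-3-[(tert-butyldiphenylsilyl)oxy]-2-methylpent-1-en-1-yl]oxolan-2-one | C1C(=O)O[C@H](/C=C(/C)[C@H](O[Si](c3ccccc3)(c3ccccc3)C(C)(C)C)CCO[Si](C)(C)C(C)(C)C)[C@H]1[C@H](O)[C@H](O)C(C)=O | intermediate
20 | (4S,5R)-4-[(4S,5S)-5-acetyl-2,2-dimethyl-1,3-dioxolan-4-yl]-5-[(1Z,3R)-5-[(tert-butyldimethylsilyl)oxy]-3-[(tert-butyldiphenylsilyl)oxy]-2-methylpent-1-en-1-yl]oxolan-2-one (cis-dioxolane) | C1C(=O)O[C@H](/C=C(/C)[C@H](O[Si](c3ccccc3)(c3ccccc3)C(C)(C)C)CCO[Si](C)(C)C(C)(C)C)[C@H]1[C@@H]2OC(C)(C)O[C@@H]2C(C)=O | intermediate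
21 | (4S,5R)-4-[(4S,5S)-5-acetyl-2,2-dimethyl-1,3-dioxolan-4-yl]-5-[(1Z,3R)-3-[(tert-butyldiphenylsilyl)oxy]-5-hydroxy-2-methylpent-1-en-1-yl]oxolan-2-one | C1C(=O)O[C@H](/C=C(/C)[C@H](O[Si](c3ccccc3)(c3ccccc3)C(C)(C)C)CCO)[C@H]1[C@@H]2OC(C)(C)O[C@@H]2C(C)=O | intermediate
22 | (4S,5R)-4-[(4S,5S)-5-acetyl-2,2-dimethyl-1,3-dioxolan-4-yl]-5-[(1Z,3R)-3-[(tert-butyldiphenylsilyl)oxy]-2-methyl-5-oxopent-1-en-1-yl]oxolan-2-one (keto-aldehyde) | C1C(=O)O[C@H](/C=C(/C)[C@H](O[Si](c3ccccc3)(c3ccccc3)C(C)(C)C)CC=O)[C@H]1[C@@H]2OC(C)(C)O[C@@H]2C(C)=O | intermediate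
23 | (4Z)-3-[(tert-butyldiphenylsilyl)oxy]-1,10-dihydroxy-8,9-(isopropylidenedioxy)germacr-4-en-12,6-olide; C3, C6, C7, C8, C9 and C10 arranged as in the target, C1 carbinol open | C1C(=O)O[C@@H]2/C=C(/C)[C@H](O[Si](c4ccccc4)(c4ccccc4)C(C)(C)C)CC(O)[C@@](C)(O)[C@H]3OC(C)(C)O[C@H]3[C@@H]12 | intermediate
24 | 11-[(dimethylamino)methyl] derivative of 23 (Mannich base; C11 open) | CN(C)CC1C(=O)O[C@@H]2/C=C(/C)[C@H](O[Si](c4ccccc4)(c4ccccc4)C(C)(C)C)CC(O)[C@@](C)(O)[C@H]3OC(C)(C)O[C@H]3[C@@H]12 | intermediate (not isolated)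
25 | 11-[(trimethylammonio)methyl] derivative of 23, iodide (C11 open) | C[N+](C)(C)CC1C(=O)O[C@@H]2/C=C(/C)[C@H](O[Si](c4ccccc4)(c4ccccc4)C(C)(C)C)CC(O)[C@@](C)(O)[C@H]3OC(C)(C)O[C@H]3[C@@H]12.[I-] | intermediate (not isolated)
26 | (4Z)-3-[(tert-butyldiphenylsilyl)oxy]-1,10-dihydroxy-8,9-(isopropylidenedioxy)germacra-4,11(13)-dien-12,6-olide; stereocentres as in 23 | C=C1C(=O)O[C@@H]2/C=C(/C)[C@H](O[Si](c4ccccc4)(c4ccccc4)C(C)(C)C)CC(O)[C@@](C)(O)[C@H]3OC(C)(C)O[C@H]3[C@@H]12 | intermediate
27 | (4Z)-3-[(tert-butyldiphenylsilyl)oxy]-10-hydroxy-8,9-(isopropylidenedioxy)-1-oxogermacra-4,11(13)-dien-12,6-olide; all stereocentres arranged as in the target | C=C1C(=O)O[C@@H]2/C=C(/C)[C@H](O[Si](c4ccccc4)(c4ccccc4)C(C)(C)C)CC(=O)[C@@](C)(O)[C@H]3OC(C)(C)O[C@H]3[C@@H]12 | intermediate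
28 | (4Z)-3-[(tert-butyldiphenylsilyl)oxy]-8,9,10-trihydroxy-1-oxogermacra-4,11(13)-dien-12,6-olide; stereocentres arranged as in the target | C=C1C(=O)O[C@@H]2/C=C(/C)[C@H](O[Si](c3ccccc3)(c3ccccc3)C(C)(C)C)CC(=O)[C@@](C)(O)[C@@H](O)[C@@H](O)[C@@H]12 | intermediate
29 | angelic acid, (2Z)-2-methylbut-2-enoic acid | C/C=C(/C)C(=O)O | starting material
30 | (2Z)-2-methylbut-2-enoic 2,4,6-trichlorobenzoic anhydride | C/C=C(/C)C(=O)OC(=O)c1c(Cl)cc(Cl)cc1Cl | intermediate (not isolated)
31 | 8-O-angeloyl derivative of 28 (C9 and C10 hydroxyls free) | C=C1C(=O)O[C@@H]2/C=C(/C)[C@H](O[Si](c3ccccc3)(c3ccccc3)C(C)(C)C)CC(=O)[C@@](C)(O)[C@@H](O)[C@@H](OC(=O)/C(C)=C\C)[C@@H]12 | intermediate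
32 | 9-O-acetyl-8-O-angeloyl derivative of 28 (3-O-TBDPS ether of the target) | C=C1C(=O)O[C@@H]2/C=C(/C)[C@H](O[Si](c3ccccc3)(c3ccccc3)C(C)(C)C)CC(=O)[C@@](C)(O)[C@@H](OC(C)=O)[C@@H](OC(=O)/C(C)=C\C)[C@@H]12 | intermediate
33 | (3R,4Z,6R,7S,8S,9S,10S)-9-acetoxy-8-[(2Z)-2-methylbut-2-enoyloxy]-3,10-dihydroxy-1-oxogermacra-4,11(13)-dien-12,6-olide (CNP0308559.3) | C=C1C(=O)O[C@@H]2/C=C(/C)[C@H](O)CC(=O)[C@@](C)(O)[C@@H](OC(C)=O)[C@@H](OC(=O)/C(C)=C\C)[C@@H]12 | target

**Count and risks**

Total steps: 22. Longest linear sequence: 21 steps (steps 1–7 and 9–22; step 8 is a one-step side branch).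

Steps most likely to fail:

Step 16 (key ring closure). Intermolecular pinacol dimerisation, simple reduction of the aldehyde, reductive cleavage of the C9–O bond of the α-alkoxy ketone, or attack on the wrong face of the acetyl group may outrun the ten-membered ring closure.

Step 12 (proline aldol). β-Elimination of the lactone carboxylate from the β-acyloxy aldehyde (through its enol or enamine), or weak catalyst control over the aldehyde face, may erode yield and diastereoselectivity. Fallback: setting out from 17, Wittig olefination with Ph3P=CHC(O)CH3 (CH2Cl2, rt) gives the (E)-enone F1. Lanthanum–BINOL-catalysed nucleophilic epoxidation (La(O-i-Pr)3, (R)-BINOL, Ph3As=O, t-BuOOH, 4 Å sieves, THF), which touches only the enone, gives the (8R,9S)-trans-epoxy ketone F2. BF3·OEt2 in acetone opens the epoxide at C8 (β to the ketone) with inversion and closes the cis-dioxolane, coming back to the route at 20.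

Step 20 (site-selective angeloylation). Loss of site selectivity between the C8 and C9 hydroxyls, masking of the C8 hydroxyl by transannular hemiketal formation with the C1 ketone, acyl migration, or angelate-to-tiglate isomerisation at 80 °C may spoil the step. Fallback (mask O8 with the ketone itself and acetylate first): setting out from 28, MeOH/PPTS converts the γ-hydroxy ketone into the transannular 1,8-epoxy methyl ketal F3 (only O8 can reach C1 through a five-membered ring). Ac2O/pyridine/DMAP then acetylates the only free secondary hydroxyl (C9) to the ketal acetate F4. Aqueous AcOH returns the ketone and the C8 hydroxyl in the 9-O-acetate F5, and angeloylation under the conditions of step 20 on this single secondary alcohol comes back to the route at 32.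

Further compounds
F1 | step 12 | (E)-enone from 17 (CHO replaced by (E)-CH=CH–C(O)CH3; stereocentres as in 17) | C1C(=O)O[C@H](/C=C(/C)[C@H](O[Si](c3ccccc3)(c3ccccc3)C(C)(C)C)CCO[Si](C)(C)C(C)(C)C)[C@H]1/C=C/C(C)=O
F2 | step 12 | (8R,9S)-trans-epoxy ketone from F1 | C1C(=O)O[C@H](/C=C(/C)[C@H](O[Si](c3ccccc3)(c3ccccc3)C(C)(C)C)CCO[Si](C)(C)C(C)(C)C)[C@H]1[C@H]2O[C@@H]2C(C)=O
F3 | step 20 | 1,8-epoxy-1-methoxy ketal of 28 (C9 and C10 hydroxyls free; C1 open) | C=C1C(=O)O[C@@H]2/C=C(/C)[C@H](O[Si](c4ccccc4)(c4ccccc4)C(C)(C)C)CC3(OC)[C@@](C)(O)[C@@H](O)[C@@H](O3)[C@@H]12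
F4 | step 20 | 9-O-acetate of F3 | C=C1C(=O)O[C@@H]2/C=C(/C)[C@H](O[Si](c4ccccc4)(c4ccccc4)C(C)(C)C)CC3(OC)[C@@](C)(O)[C@@H](OC(C)=O)[C@@H](O3)[C@@H]12
F5 | step 20 | 9-O-acetyl derivative of 28 with free C8 hydroxyl | C=C1C(=O)O[C@@H]2/C=C(/C)[C@H](O[Si](c3ccccc3)(c3ccccc3)C(C)(C)C)CC(=O)[C@@](C)(O)[C@@H](OC(C)=O)[C@@H](O)[C@@H]12
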